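**Two runs.** The constants of these flasks were unknown to me, so I began from the two earlier runs.

| flask | solid substrate | remark | time |
|---|---|---|---|
| south-east | 0.020 M | run made earlier |  |
| south | 0.16 M | run made earlier |  |
| dusk | 0.25 M |  | 25 h |
| noon | 0.15 M |  | 25 h |
| autumn | 0.068 M |  | 25 h |
| spring | 0.025 M |  | 25 h |
| midnight | 0.050 M |  | 25 h |

| run | time / h | target / % | solid substrate / % |
|---|---|---|---|
| south-east | 2.00 | 4.0 | 94.4 |
| south-east | 3.00 | 7.8 | 89.6 |
| south-east | 6.00 | 15.2 | 83.3 |
| south-east | 10.0 | 26.8 | 71.8 |
| south-east | 15.0 | 41.2 | 55.9 |
| south-east | 25.0 | 68.5 | 30.2 |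
| south | 1.50 | 0.5 | 97.7 |
| south | 5.00 | 0.8 | 98.2 |
| south | 8.00 | 4.4 | 97.3 |
| south | 15.0 | 4.2 | 93.7 |
| south | 20.0 | 7.1 | 91.9 |
| south | 25.0 | 11.0 | 90.6 |

(scatter of a reading: 1 percentage point)

- solid, in amounts per volume of the solution: solid substrate
- the numbers in the tables scatter with a standard deviation of 1 percentage point
- at the start none of the solid substrate is in solution
- what has only dissolved of solid substrate counts as not reacted

1. the flasks by amount of target, in percent of the solid substrate charged, highest first, at 25 h (dusk / noon / autumn / spring / midnight)
2. the amount of target, in percent of the solid substrate charged of the flask you put first, at 25 h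
3. the amount of target, in percent of the solid substrate charged of the flask you put last, at 25 h

**Molar balance.** I counted the target in moles per litre, not in percent. The south-east run reached 68.5% of 0.020 M at 25.0 h, which makes 5.48 × 10⁻⁴ M h⁻¹. I carried this as the feed rate, the target gained per litre and hour while undissolved solid stands, a zero-order rate. The last south reading gives 7.04 × 10⁻⁴ M h⁻¹, which is 1.28 times the feed rate on 8.00 times the charge, so the gain did not follow the charge. I trusted the south-east figure, because a percentage point there weighs less in moles.

**First estimate.** While undissolved solid stands and the feed rate holds, the percentage is the feed rate times the time, divided by the charge. At 25 h this gave 54.8% for spring, which has the smallest charge, and 5.48% for dusk, which has the largest.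

**Weak link.** The line might have bent as the solid thinned in spring. But the south-east run, with a smaller charge, gave 5.36 × 10⁻⁴ M h⁻¹ up to 10.0 h, close to its rate over the whole run, so I kept the estimate.

**The forecast.** It read spring > midnight > autumn > noon > dusk, with 56% first and 5.7% last, a little above my two figures, on the ground that “the absolute rate is nearly independent of charge”.

**The result.** The flasks came out as spring > midnight > autumn > noon > dusk, with 54.9% in spring and 5.49% in dusk. The by-product stood at 0.0138 M in spring and 0.0138 M in dusk, equal on charges 10.0 times apart. The feed rate gives 20.1% for autumn, and the flask gave 20.2%.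

    solid substrate ⇌ starting material, rate k1*(cs1 - [starting material]) while solid is left; crystals form when [starting material] > cs1 (solubility = 9.10 mM, k = 0.0652 h⁻¹)
    starting material ⇌ target + by-product (K = 1.40 M, k = 2.05 h⁻¹)
    starting material + target → side product (k = 1.71 L mol⁻¹ h⁻¹)

**Second flask.** For dusk read at 6.0 h, the feed rate gives 1.32%. The computed flask holds 1.27%.

The earlier runs and the new flask are calculated from invented constants, noise included.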